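(The data were computed for substances that don't exist; the scatter is artificial.)

I decide to follow L first and leave the rates aside, so I begin with what each flask is given.

| flask | Z | L | remark | time |
|---|---|---|---|---|
| Monday's | 0.33 M | 0.285 M (in portions, 4) | run made earlier; portions every 3.0 min |  |
| eta | 0.30 M | 0.285 M (in portions, 4) | the portions of L follow each other after 3.0 min, the first at the start | 12 min |
| gamma | 0.30 M | 0.150 M (in portions, 4) | the portions of L follow each other after 6.0 min, the first at the start | 12 min |
| delta | 0.30 M | 0.800 M (in portions, 4) | the portions of L follow each other after 2.0 min, the first at the start | 12 min |
| theta | 1.0 M | 0.150 M (in portions, 4) | the portions of L follow each other after 3.0 min, the first at the start | 12 min |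
| zeta | 0.30 M | 0.200 M (in portions, 4) | the portions of L follow each other after 0.80 min, the first at the start | 12 min |

For theta, L over Z is 15.0%. I call this ratio of L charged to Z charged the L ceiling: it is the most Q, in percent of the Z charged, if I assume that each L makes at most one Q, with L as the limiting reagent. But a portion must be in before it can count. Gamma has two portions in before 12 min, so its ceiling at that time is 25.0%, higher than theta's. Delta has more L than Z, so the ceiling tells me nothing there.

- Monday's (time / min: Q / %): 0.667: 0; 2.00: 4; 3.00: 8; 5.00: 15; 8.00: 23

(each reading ± 2 percentage points)

Monday's flask has a ceiling of 86.4% for its whole charge, but its last reading is 23% at 8.00 min. So these readings stop below that ceiling and do not test whether Q reaches one. Gamma's ceiling lies below those of zeta, eta and delta, so by the ceilings I commit to theta last and gamma just above it, and I take the ceilings as upper bounds, not as estimates.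

- the earlier runs were read with a standard deviation of 2 percentage points
- percentages count the whole charge, also what has not yet gone in
- a reading or a percentage of Q counts all its forms, free or not

1. ranking by amount of Q, in percent of the Z charged, from high to low, at 12 min (eta / gamma / delta / theta / zeta)
2. the amount of Q, in percent of the Z charged of the flask you put first, at 12 min
3. the amount of Q, in percent of the Z charged of the flask you put last, at 12 min

The forecast gives delta > zeta > eta > gamma > theta, with 35% for the first flask and 14.5% for the last, and it holds that “the other two are L-limited”. Its low lies close to my ceiling for theta, since it is what one gets with all of the L turned into Q. There we part: I hold that figure as a bound, the forecast as a value.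

The flasks give delta > zeta > eta > gamma > theta, with delta at 66.5% and theta at 7.98%.

    Z + L → E (k = 0.0118 /M/s)
    E → Q (k = 0.0267 /s)
    X ⇌ Q, rate k3*(cs3 - [Q]) while solid is left; crystals form when [Q] > cs3 (solubility = 3.40 mM, k = 0.860 /s)
    2 Z → G (k = 0.00515 /M/s)

Theta's Q, all forms counted, reaches about half of its ceiling, and 45% of its L is still there at 12.0 min. In theta the path from 2 Z to G has half of its turnover up to that time behind it by 1.17 min, the path from E to Q by 5.33 min. At 12.0 min theta holds 82.6% as G, each G counted as two Z, and 9.08% as Z. A flask like theta with 0.25 M of Z has a ceiling of 60.0%, and it holds 22.2% of Q at 12.0 min.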